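Ring C is taken apart as a formal [4+2]. The four-atom unit C4a=C8a-O1-C2 is an aryloxymethyl cation released from a ring A acyloxymethyl ether. The two-atom unit C3-C4 is a chiral arylacetyl imide enolate that acts as a ketene equivalent. In one TiCl4-mediated operation C3 captures C2, which sets (3R), and the chelated imide carbonyl C4 then acylates C4a and expels the auxiliary. The step exploits the alternating polarity C2(+), C3(-), C4(+), C4a(-). It also exploits the mirror plane of the phloroglucinol ring A through C6 and C8a, which makes C4a and C8 equivalent. Both precursors already carry their prenyl groups, and only desilylation follows.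

Key step: step 8

Remark: flavonoid numbering is used (O1, C2, C3, C4, C4a, C5 to C8, C8a; ring B primed). With the CIP order C4 > C2 > C1' > H, the stereocentre of the target is (3R). TBS = tert-butyldimethylsilyl, prenyl = 3-methylbut-2-en-1-yl. Compounds 1, 2, 6, 9, 12 and 14 are assumed to be purchasable.

Step 1
Reactants: 1 phloroglucinol; 2 chloromethyl pivalate
Product: 3 (3,5-dihydroxyphenoxy)methyl pivalate
Conditions: 1 (3 equiv), 2 (1 equiv), K2CO3 (1 equiv), DMF, 0 °C to rt
Reagents that add atoms: none
Why: Williamson ether synthesis in which the hard chloromethyl ester alkylates the phenoxide at oxygen, the excess of triol holds the reaction at the monoether, and the hindered pivaloyl group resists acyl transfer to the free phenols.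

Step 2
Reactants: 3 (3,5-dihydroxyphenoxy)methyl pivalate
Product: 4 (3,5-dihydroxy-4-iodophenoxy)methyl pivalate
Conditions: iodine (1.0 equiv), NaHCO3 (1.1 equiv), THF/H2O, 0 °C
Reagents that add atoms: iodine, [I][I]
Why: Electrophilic aromatic iodination of 5-alkoxyresorcinols under bicarbonate conditions is known to go to the carbon between the two free hydroxyl groups, which here is the carbon para to the acetal oxygen (the future C6).

Step 3
Reactants: 4 (3,5-dihydroxy-4-iodophenoxy)methyl pivalate
Product: 5 [3,5-bis(tert-butyldimethylsilyloxy)-4-iodophenoxy]methyl pivalate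
Conditions: TBSCl (2.5 equiv), imidazole (5 equiv), DMF, rt
Reagents that add atoms: tert-butyldimethylsilyl chloride, CC(C)(C)[Si](C)(C)Cl
Why: Standard silyl ether formation, chosen because aryl TBS ethers tolerate TiCl4 whereas acetal protecting groups would compete with the pivaloyloxymethyl ether as cation sources in step 8.

Step 4
Reactants: 5 [3,5-bis(tert-butyldimethylsilyloxy)-4-iodophenoxy]methyl pivalate; 6 prenyl bromide (1-bromo-3-methylbut-2-ene)
Product: 8 [3,5-bis(tert-butyldimethylsilyloxy)-4-(3-methylbut-2-en-1-yl)phenoxy]methyl pivalate, via arylmagnesium chloride 7 (not isolated)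
Conditions: iPrMgCl·LiCl (1.1 equiv), THF, -20 °C; CuBr·SMe2 (10 mol%), 6 (1.5 equiv), -20 to 0 °C
Reagents that add atoms: none
Why: Iodine-magnesium exchange followed by copper-catalysed allylic substitution, in which the exchange outruns attack on the hindered pivalate at low temperature, magnesium unlike lithium does not trigger O-to-C silyl migration, and the doubly ortho-substituted aryl nucleophile attacks the primary carbon of 6 to give the linear prenyl group.

Step 5
Reactants: 9 2-(3-bromo-4-hydroxyphenyl)acetic acid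
Product: 11 2-[3-bromo-4-(tert-butyldimethylsilyloxy)phenyl]acetic acid, via silyl ester 10 (not isolated)
Conditions: TBSCl (2.3 equiv), imidazole (5 equiv), DMF, rt; then THF/H2O/AcOH, rt
Reagents that add atoms: tert-butyldimethylsilyl chloride, CC(C)(C)[Si](C)(C)Cl
Why: Silylation of both acidic groups followed by selective hydrolysis, since a silyl ester is cleaved by aqueous acetic acid much faster than an aryl silyl ether.

Step 6
Reactants: 11 2-[3-bromo-4-(tert-butyldimethylsilyloxy)phenyl]acetic acid; 12 (S)-4-benzyl-1,3-oxazolidin-2-one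
Product: 13 (S)-4-benzyl-3-{2-[3-bromo-4-(tert-butyldimethylsilyloxy)phenyl]acetyl}-1,3-oxazolidin-2-one
Conditions: DCC (1.1 equiv), DMAP (10 mol%), CH2Cl2, 0 °C to rt
Reagents that add atoms: none
Why: Carbodiimide coupling with DMAP catalysis (Steglich-type acylation) N-acylates the oxazolidinone directly and leaves the stereocentre of the auxiliary untouched.

Step 7
Reactants: 13 (S)-4-benzyl-3-{2-[3-bromo-4-(tert-butyldimethylsilyloxy)phenyl]acetyl}-1,3-oxazolidin-2-one; 14 tributyl(3-methylbut-2-en-1-yl)stannane
Product: 15 (S)-4-benzyl-3-{2-[4-(tert-butyldimethylsilyloxy)-3-(3-methylbut-2-en-1-yl)phenyl]acetyl}-1,3-oxazolidin-2-one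
Conditions: 14 (1.3 equiv), Pd(PPh3)4 (5 mol%), DMF, 100 °C
Reagents that add atoms: none
Why: Stille coupling under neutral conditions spares the imide and the silyl ether, and carbon-carbon bond formation at the less hindered allyl terminus should give the linear prenyl arene.

Step 8
Reactants: 15 (S)-4-benzyl-3-{2-[4-(tert-butyldimethylsilyloxy)-3-(3-methylbut-2-en-1-yl)phenyl]acetyl}-1,3-oxazolidin-2-one; 8 [3,5-bis(tert-butyldimethylsilyloxy)-4-(3-methylbut-2-en-1-yl)phenoxy]methyl pivalate
Product: 18 (3R)-5,7-bis(tert-butyldimethylsilyloxy)-3-[4-(tert-butyldimethylsilyloxy)-3-(3-methylbut-2-en-1-yl)phenyl]-6-(3-methylbut-2-en-1-yl)chroman-4-one, via titanium enolate 16 (not isolated), via alkylated imide 17 (not isolated)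
Conditions: 15, TiCl4 (1.1 equiv), iPr2NEt (1.05 equiv), CH2Cl2, 0 °C; TiCl4 (1.0 equiv), slow addition of 8 (1.1 equiv), -78 to 0 °C; TiCl4 (1.5 equiv), 0 °C to rt; aq NH4Cl
Reagents that add atoms: none
Why: Proposed new method: soft enolisation of 15 gives the chelated Z trichlorotitanium enolate 16, TiCl4 ionises the C2-O(pivaloyl) bond of 8 (the carboxylate leaves because only the aryloxy-stabilised cation O1=C2 is viable), and C3 attacks C2 to give 17. The new stereocentre C3 is controlled by the benzyl group of the (S)-auxiliary, which shields one face of the chelated enolate so that C2 arrives on the opposite face and (3R) results. On warming with more TiCl4 the chelated imide carbonyl C4 is attacked by C4a, which is ortho to O1 and ortho and para to the two silyloxy groups, and the tetrahedral intermediate expels the titanium-bound oxazolidinone, which takes up the arenium proton; ring C closes here in a 6-exo-trig mode at the exocyclic C4=O bond. The first half is the known Evans asymmetric alkylation of titanium enolates with alkoxymethyl electrophiles, and the second half is closest to the TiCl4-promoted C-acylation of electron-rich arenes and heteroarenes by N-acylbenzotriazoles and to Friedel-Crafts acylation with activated amides, but an N-acyloxazolidinone has not been shown as the acyl donor. Site selectivity in the acylation needs no control because the mirror plane of 8 through C6 and C8a makes C4a and C8 equivalent and C6 is blocked, while slow addition of 8 to preformed 16 favours the enolate over arene or prenyl carbons in the capture of the cation. The configuration should hold because allylic 1,3-strain disfavours re-enolisation of 17 and because iPr2NEt is kept below TiCl4, so that no free amine meets the ketone.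

Step 9
Reactants: 18 (3R)-5,7-bis(tert-butyldimethylsilyloxy)-3-[4-(tert-butyldimethylsilyloxy)-3-(3-methylbut-2-en-1-yl)phenyl]-6-(3-methylbut-2-en-1-yl)chroman-4-one
Product: 19 (3R)-5,7-dihydroxy-3-[4-hydroxy-3-(3-methylbut-2-en-1-yl)phenyl]-6-(3-methylbut-2-en-1-yl)chroman-4-one
Conditions: Et3N·3HF, THF, 0 °C to rt
Reagents that add atoms: none
Why: Fluoride-mediated cleavage of the three aryl silyl ethers in a slightly acidic medium, so that no phenoxide or amine base can enolise C3 and no strong acid can cyclise the ortho-prenylphenols to chromans.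

Compound list
1 | phloroglucinol (benzene-1,3,5-triol) | Oc1cc(O)cc(O)c1 | starting material
2 | chloromethyl pivalate | CC(C)(C)C(=O)OCCl | starting material
3 | (3,5-dihydroxyphenoxy)methyl pivalate | CC(C)(C)C(=O)OCOc1cc(O)cc(O)c1 | intermediate
4 | (3,5-dihydroxy-4-iodophenoxy)methyl pivalate | CC(C)(C)C(=O)OCOc1cc(O)c(I)c(O)c1 | intermediate
5 | [3,5-bis(tert-butyldimethylsilyloxy)-4-iodophenoxy]methyl pivalate | CC(C)(C)C(=O)OCOc1cc(O[Si](C)(C)C(C)(C)C)c(I)c(O[Si](C)(C)C(C)(C)C)c1 | intermediate
6 | prenyl bromide (1-bromo-3-methylbut-2-ene) | CC(C)=CCBr | starting material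
7 | {2,6-bis(tert-butyldimethylsilyloxy)-4-[(pivaloyloxy)methoxy]phenyl}magnesium chloride | CC(C)(C)C(=O)OCOc1cc(O[Si](C)(C)C(C)(C)C)c([Mg]Cl)c(O[Si](C)(C)C(C)(C)C)c1 | intermediate
8 | [3,5-bis(tert-butyldimethylsilyloxy)-4-(3-methylbut-2-en-1-yl)phenoxy]methyl pivalate | CC(C)(C)C(=O)OCOc1cc(O[Si](C)(C)C(C)(C)C)c(CC=C(C)C)c(O[Si](C)(C)C(C)(C)C)c1 | intermediate
9 | 2-(3-bromo-4-hydroxyphenyl)acetic acid | OC(=O)Cc1ccc(O)c(Br)c1 | starting material
10 | tert-butyldimethylsilyl 2-[3-bromo-4-(tert-butyldimethylsilyloxy)phenyl]acetate | CC(C)(C)[Si](C)(C)OC(=O)Cc1ccc(O[Si](C)(C)C(C)(C)C)c(Br)c1 | intermediate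
11 | 2-[3-bromo-4-(tert-butyldimethylsilyloxy)phenyl]acetic acid | OC(=O)Cc1ccc(O[Si](C)(C)C(C)(C)C)c(Br)c1 | intermediate
12 | (S)-4-benzyl-1,3-oxazolidin-2-one | O=C1N[C@@H](Cc2ccccc2)CO1 | starting material
13 | (S)-4-benzyl-3-{2-[3-bromo-4-(tert-butyldimethylsilyloxy)phenyl]acetyl}-1,3-oxazolidin-2-one | O=C(Cc1ccc(O[Si](C)(C)C(C)(C)C)c(Br)c1)N1C(=O)OC[C@@H]1Cc1ccccc1 | intermediate
14 | tributyl(3-methylbut-2-en-1-yl)stannane | CCCC[Sn](CCCC)(CCCC)CC=C(C)C | starting material
15 | (S)-4-benzyl-3-{2-[4-(tert-butyldimethylsilyloxy)-3-(3-methylbut-2-en-1-yl)phenyl]acetyl}-1,3-oxazolidin-2-one | O=C(Cc1ccc(O[Si](C)(C)C(C)(C)C)c(CC=C(C)C)c1)N1C(=O)OC[C@@H]1Cc1ccccc1 | intermediate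
16 | Z trichlorotitanium enolate of 15 | Cl[Ti](Cl)(Cl)O/C(=C\c1ccc(O[Si](C)(C)C(C)(C)C)c(CC=C(C)C)c1)N1C(=O)OC[C@@H]1Cc1ccccc1 | intermediate
17 | (S)-4-benzyl-3-{(2R)-3-[3,5-bis(tert-butyldimethylsilyloxy)-4-prenylphenoxy]-2-[4-(tert-butyldimethylsilyloxy)-3-prenylphenyl]propanoyl}-1,3-oxazolidin-2-one | O=C([C@@H](COc1cc(O[Si](C)(C)C(C)(C)C)c(CC=C(C)C)c(O[Si](C)(C)C(C)(C)C)c1)c1ccc(O[Si](C)(C)C(C)(C)C)c(CC=C(C)C)c1)N1C(=O)OC[C@@H]1Cc1ccccc1 | intermediate
18 | (3R)-5,7-bis(tert-butyldimethylsilyloxy)-3-[4-(tert-butyldimethylsilyloxy)-3-prenylphenyl]-6-prenylchroman-4-one | CC(C)=CCc1cc([C@@H]2COc3cc(O[Si](C)(C)C(C)(C)C)c(CC=C(C)C)c(O[Si](C)(C)C(C)(C)C)c3C2=O)ccc1O[Si](C)(C)C(C)(C)C | intermediate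
19 | (3R)-5,7-dihydroxy-3-(4-hydroxy-3-prenylphenyl)-6-prenylchroman-4-one | CC(C)=CCc1cc([C@@H]2COc3cc(O)c(CC=C(C)C)c(O)c3C2=O)ccc1O | target

Total step count: 9. Longest linear sequence: 6 (steps 1, 2, 3, 4, 8, 9).

Steps most likely to fail

Step 8. Several processes threaten this step:
- Acyl transfer from the chelated imide to ring A may stall after the alkylation.
- The excess Lewis acid may protonate or hydrochlorinate the prenyl side chains.
- The excess Lewis acid may strip silyl groups. Loss of the C5 silyl group alone would be harmless, since step 9 removes them all.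
- The ketone may enolise on titanium, which would erode the optical purity.

The fallback uses known chemistry only. It sets out from 17, which is isolated by quenching after the second stage at 0 °C. Cleavage of the auxiliary with LiOH/H2O2 (THF/H2O, 0 °C, short contact) should give (2R)-3-[3,5-bis(tert-butyldimethylsilyloxy)-4-prenylphenoxy]-2-[4-(tert-butyldimethylsilyloxy)-3-prenylphenyl]propanoic acid F1. Trifluoroacetic anhydride (CH2Cl2, 0 °C) converts it into the mixed trifluoroacetic anhydride F2. This closes ring C by intramolecular Friedel-Crafts acylation and comes back to the route at 18.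

Step 4. The Grignard reagent may attack the acyloxymethyl acetal, a silyl group may migrate from oxygen to the metallated carbon, or the allylic substitution may occur with transposition. The fallback sets out from 4 and reverses the order of events. Stille coupling of the free iodoresorcinol with 14 (Pd2(dba)3, AsPh3, DMF, 60 °C) should give (3,5-dihydroxy-4-prenylphenoxy)methyl pivalate F3. Silylation (TBSCl, imidazole, DMF) then comes back to the route at 8.

Step 2. Iodination may occur at the carbons ortho to the acetal oxygen, may go on to polyiodination, or the iodine may be lost again on handling. The fallback sets out from 1 and places the prenyl group by a sigmatropic shift instead of by halogenation: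
- Statistical silylation (TBSCl 2 equiv, imidazole) gives 3,5-bis(tert-butyldimethylsilyloxy)phenol F4.
- O-alkylation with 6 (K2CO3, acetone) gives 1,3-bis(tert-butyldimethylsilyloxy)-5-(prenyloxy)benzene F5.
- An Eu(fod)3-catalysed tandem Claisen-Cope rearrangement (CHCl3, 60 °C) carries the prenyl group over the ortho dienone to the para carbon and gives 3,5-bis(tert-butyldimethylsilyloxy)-4-prenylphenol F6.
- Williamson alkylation with 2 (K2CO3, DMF) comes back to the route at 8.

Further compounds
F1 | step 8 | (2R)-3-[3,5-bis(tert-butyldimethylsilyloxy)-4-prenylphenoxy]-2-[4-(tert-butyldimethylsilyloxy)-3-prenylphenyl]propanoic acid | OC(=O)[C@@H](COc1cc(O[Si](C)(C)C(C)(C)C)c(CC=C(C)C)c(O[Si](C)(C)C(C)(C)C)c1)c1ccc(O[Si](C)(C)C(C)(C)C)c(CC=C(C)C)c1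
F2 | step 8 | mixed trifluoroacetic anhydride of F1 | O=C(OC(=O)C(F)(F)F)[C@@H](COc1cc(O[Si](C)(C)C(C)(C)C)c(CC=C(C)C)c(O[Si](C)(C)C(C)(C)C)c1)c1ccc(O[Si](C)(C)C(C)(C)C)c(CC=C(C)C)c1
F3 | step 4 | (3,5-dihydroxy-4-prenylphenoxy)methyl pivalate | CC(C)(C)C(=O)OCOc1cc(O)c(CC=C(C)C)c(O)c1
F4 | step 2 | 3,5-bis(tert-butyldimethylsilyloxy)phenol | Oc1cc(O[Si](C)(C)C(C)(C)C)cc(O[Si](C)(C)C(C)(C)C)c1
F5 | step 2 | 1,3-bis(tert-butyldimethylsilyloxy)-5-(prenyloxy)benzene | CC(C)=CCOc1cc(O[Si](C)(C)C(C)(C)C)cc(O[Si](C)(C)C(C)(C)C)c1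
F6 | step 2 | 3,5-bis(tert-butyldimethylsilyloxy)-4-prenylphenol | CC(C)=CCc1c(O[Si](C)(C)C(C)(C)C)cc(O)cc1O[Si](C)(C)C(C)(C)C
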